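The constants used here were drawn at random within sensible limits; what happens was integrated by code.

Litres per mole per second is the unit of the one step here with no way back, L pairing to L2 at 0.0266 L mol⁻¹ s⁻¹.

L 0.87 M; time 6.0 min

1. why nothing more happens at 6.0 min, or that something still does (it is still moving / forward and back rates have come level / all of L has reacted)
2. how much E there is at 6.0 min, in percent of the L charged

- percent here means L units held: one L2 counts as two
- what is said of E includes Q
- a doubled species enters its step squared and goes two at a time
- Q is a solid; its amount is given per volume of the solution
- the reaction counts as stopped when no species that holds the L changes by six tenths of a point or more over the second half of the time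
- run time (flask): 6.0 min

I call L, E and G together the pool, P. In this flask G follows L with a relaxation half-life of 0.172 s, sooner than E's 0.188 min. That second time is short against 6.0 min, so I treat both as a pre-equilibrium: E stands at 0.524 of L, and G at 0.10 of L. L then holds a share f of the pool, one over one plus those two constants, which is 0.616. Pairing sees L, so P falls at second order with the pool constant κ, which is 2 times the pairing constant times f squared: 0.0202 L mol⁻¹ s⁻¹. The inverse of P climbs in a straight line from the inverse of the charge, with slope κ.

Now I draw E in this flask. It starts at a slope of 0.0184 M s⁻¹. Its knee comes near two relaxation times, 0.543 min, when the line gives P as 0.553 M. E is then about 0.154 M, below the solubility of 0.18 M, so I expect no crystals. After that E sinks with the pool. At 6.0 min P is 0.119 M, which makes E 4.41% of the charge. Over the second half L loses 6.39% of the charge, so I say it is still moving.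

The forecast says it is still moving and 4.6%, a little above my figure. Its ground is that “the pool drains only through second-order dimerisation”.

The flask gives it is still moving and 4.71%, with Q at 0%.

    Q ⇌ E, rate k1*(cs1 - [E]) while solid is left; crystals form when [E] > cs1 (cs1 = 0.18 M, k1 = 1.78 s⁻¹)
    2 L → L2 (k2 = 0.0266 L mol⁻¹ s⁻¹)
    L ⇌ E (K3 = 0.524, k3 = 0.0211 s⁻¹)
    L ⇌ G (K4 = 0.10, k4 = 0.366 s⁻¹)

At 6.00 min this flask reads L at 0.603 of the pool, against my f of 0.616. The neighbour flask is charged with 0.22 M of L, about a quarter of the first charge, and runs for the same time. With the same κ, its pool comes to 0.0847 M. So E comes to 12.4% of its own charge, a larger percentage than in the first flask. Simulated, the neighbour flask holds 12.7% E at 6.00 min.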